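**Retrosynthetic overview**
1. Thiophene–thiophene bond: 2-bromo-5-iodothiophene 1 + 2-thienylzinc bromide 2 ⇐ 5-bromo-2,2'-bithiophene 3 (iodide-selective Negishi coupling).
2. C(sp2)–C(sp) bond: 3 + but-1-en-3-yne 4 ⇐ enyne 5 (Sonogashira coupling).
3. Key disconnection: both cyclobutane bonds (CH2–CH2 and CH–CH) are cut at once: 2 × 5 ⇐ open-chain radical cation 6 ⇐ cardopatine 7. The forward reaction is a catalytic enantioselective radical-cation [2+2] cyclodimerisation of the achiral enyne, instead of attaching the bithienyl arms to a pre-resolved diethynylcyclobutane.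
4. Ring order: the thiophene rings are bought; the cyclobutane is the only ring made, and it is made last together with both stereocentres.

Assumption: but-1-en-3-yne is bought as its commercial solution in xylene (about 50 wt%); which enantiomer of the chiral IDPi anion gives the (1R,2R) product must be found by experiment, the route is written with that enantiomer, and its mirror image gives the (1S,2S) product.

**Step 1**
Reactants: 1 2-bromo-5-iodothiophene; 2 2-thienylzinc bromide (0.5 M in THF)
Product: 3 5-bromo-2,2'-bithiophene
Conditions: Pd(PPh3)4 (2 mol%), 2 (1.05 equiv), THF, 0 °C to rt, 3 h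
Reagents that add atoms: none
Why: Negishi cross-coupling, in which zerovalent palladium inserts into the C–I bond far faster than into the C–Br bond at room temperature, so exactly one thienyl group is delivered and the bromide is kept for step 2; no stereocentre is formed.

**Step 2**
Reactants: 3 5-bromo-2,2'-bithiophene; 4 but-1-en-3-yne (3 equiv, solution in xylene)
Product: 5 5-(but-3-en-1-yn-1-yl)-2,2'-bithiophene
Conditions: PdCl2(PhCN)2 (3 mol%), [HP(t-Bu)3]BF4 (6 mol%), CuI (2 mol%), i-Pr2NH (2 equiv), dioxane, rt, sealed flask, argon, dark, 12 h
Reagents that add atoms: none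
Why: Sonogashira coupling with the bulky electron-rich P(t-Bu)3 ligand lets the thienyl bromide react at room temperature, which keeps the volatile, polymerisable enyne 4 in solution and leaves its vinyl group untouched; no stereocentre is formed.

**Step 3**
Reactants: 5 5-(but-3-en-1-yn-1-yl)-2,2'-bithiophene (two molecules)
Product: 7 cardopatine [(1R,2R)-1,2-bis((2,2'-bithiophen-5-yl)ethynyl)cyclobutane], via open-chain distonic radical cation 6 (not isolated)
Conditions: 9-mesitylthioxanthylium salt of a confined BINOL-derived imidodiphosphorimidate (IDPi) anion (N-triflyl core, 3,3'-diaryl wings; 3 mol%), CH2Cl2/pentane 1:1 (0.1 M), −78 °C, green LED (525 nm), argon, 24 h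
Reagents that add atoms: none
Why: Proposed new method: a hole-catalysed (radical-cation) [2+2] cyclodimerisation run under asymmetric counteranion-directed photoredox catalysis, in which the photoexcited thioxanthylium cation oxidises the electron-rich enyne 5 (only the catalyst absorbs at 525 nm), the radical cation joins a neutral 5 CH2-to-CH2 (head-to-head, because spin and charge then both sit on propargylic carbons conjugated to bithienyl) to give 6, and 6, held as a contact ion pair in the chiral pocket of the non-basic IDPi anion in the non-polar cold medium, closes the CH–CH bond to the trans ring (trans by avoiding eclipsed alkynyl groups, (1R,2R) by the anion) before electron transfer from fresh 5 or from the thioxanthyl radical releases neutral 7 with nothing split off; the closest known reactions are the hole-catalysed head-to-head cyclodimerisation of N-vinylcarbazole (trans product only) and of 4-methoxystyrene, and the enantioselective cyclopropanation of styrene radical cations paired with IDPi anions.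

**Compound list**
1 | 2-bromo-5-iodothiophene | Brc1ccc(I)s1 | starting material
2 | 2-thienylzinc bromide (thiophen-2-ylzinc bromide, 0.5 M in THF) | Br[Zn]c1cccs1 | starting material
3 | 5-bromo-2,2'-bithiophene | Brc1ccc(-c2cccs2)s1 | intermediate
4 | but-1-en-3-yne (vinylacetylene) | C=CC#C | starting material
5 | 5-(but-3-en-1-yn-1-yl)-2,2'-bithiophene | C=CC#Cc1ccc(-c2cccs2)s1 | intermediate
6 | open-chain distonic radical cation, 1,8-bis(2,2'-bithiophen-5-yl)octa-1,7-diyne-3,6-diyl radical cation (not isolated) | C(#C[CH]CC[CH+]C#Cc1ccc(-c2cccs2)s1)c1ccc(-c2cccs2)s1 | intermediate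
7 | cardopatine, (1R,2R)-1,2-bis[(2,2'-bithiophen-5-yl)ethynyl]cyclobutane | C(#C[C@@H]1CC[C@H]1C#Cc1ccc(-c2cccs2)s1)c1ccc(-c2cccs2)s1 | target

**Total step count:** 3
**Longest linear sequence:** 3 (1 → 3 → 5 → 7)

**Steps most likely to fail, most risky first**

Step 3. Risks: enantiocontrol by ion pairing is unproven for an enyne radical cation; the cis dimer may form; the open-chain cation may oligomerise; the bithienyl radical cation may couple at its free α-position. Fallback, from 5 back to 7: irradiate 5 with thioxanthen-9-one (10 mol%) at 405 nm in degassed acetone at 0 °C. This is a triplet-sensitised [2+2] photodimerisation through a 1,4-biradical with no asymmetric induction. It gives the racemic trans dimer, that is 7 together with (1S,2S)-1,2-bis[(2,2'-bithiophen-5-yl)ethynyl]cyclobutane F4, plus the cis dimer isocardopatine F5. Remove F5 by chromatography on silica, then separate F4 from 7 by preparative HPLC on a cellulose tris(3,5-dimethylphenylcarbamate) phase (hexane/i-PrOH). The absolute configuration is then secured by resolution instead of by the catalyst.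

Step 2. Risks: loss of the volatile enyne 4, Glaser homocoupling, and polymerisation of 4 or 5. Fallback, from 3 back to 5: couple 3 with but-3-yn-1-ol under the same Sonogashira conditions to give 4-(2,2'-bithiophen-5-yl)but-3-yn-1-ol F2. Convert it with MsCl and Et3N in CH2Cl2 at 0 °C into 4-(2,2'-bithiophen-5-yl)but-3-yn-1-yl methanesulfonate F3. Eliminate with DBU in THF at rt to form the vinyl group and return to 5. The alkene is made after the coupling, so no vinylacetylene is handled.

Step 1. Risks: double coupling to terthiophene, or erosion of the iodide/bromide selectivity. Fallback, from 2 back to 3: couple 2 with 2-bromothiophene (Pd(PPh3)4, THF, 50 °C) to give 2,2'-bithiophene F1. Brominate once at the free α-position with N-bromosuccinimide (1.0 equiv, DMF, 0 °C, dark) to return to 3. The halogen is introduced by electrophilic substitution after the biaryl bond, so no chemoselective coupling is needed.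

**Further compounds**
F1 | step 1 | 2,2'-bithiophene | c1csc(-c2cccs2)c1
F2 | step 2 | 4-(2,2'-bithiophen-5-yl)but-3-yn-1-ol | OCCC#Cc1ccc(-c2cccs2)s1
F3 | step 2 | 4-(2,2'-bithiophen-5-yl)but-3-yn-1-yl methanesulfonate | CS(=O)(=O)OCCC#Cc1ccc(-c2cccs2)s1
F4 | step 3 | (1S,2S)-1,2-bis[(2,2'-bithiophen-5-yl)ethynyl]cyclobutane | C(#C[C@H]1CC[C@@H]1C#Cc1ccc(-c2cccs2)s1)c1ccc(-c2cccs2)s1
F5 | step 3 | isocardopatine, cis-(1R,2S)-1,2-bis[(2,2'-bithiophen-5-yl)ethynyl]cyclobutane (meso) | C(#C[C@@H]1CC[C@@H]1C#Cc1ccc(-c2cccs2)s1)c1ccc(-c2cccs2)s1
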